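3 questions stand below, and one quantity serves them all: the selectivity factor, which compares how fast partner takes each hand.

the same everywhere: left-handed substrate 32 mM; right-handed substrate 32 mM; racemization catalyst 1.6 mM; impurity 1.5 mM

| run | solid reagent | remark | time |
|---|---|---|---|
| west | 48 mM | run made earlier |  |
| east | 72 mM | run made earlier |  |
| beta | 96.0 mM |  | 30 min |
| epsilon | 96.0 mM |  | 15 min |

| run | time / min | right-handed substrate / % | left-handed substrate / % |
|---|---|---|---|
| west | 3.00 | 48 | 31 |
| west | 6.00 | 46 | 18 |
| west | 15.0 | 37 | 2 |
| west | 40.0 | 26 | 1 |
| east | 3.00 | 48 | 33 |
| east | 6.00 | 42 | 19 |
| east | 15.0 | 34 | 2 |
| east | 40.0 | 19 | 3 |

(standard deviation of a reading: 1.5 percentage points)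

* which of the two ends with the higher excess of right-handed substrate over left-handed substrate among what is left of the two ("neither" if they lie within 2 percentage points) (beta / epsilon / neither)
* excess of right-handed substrate over left-handed substrate among what is left of the two at the end, beta
* excess of right-handed substrate over left-handed substrate among what is left of the two at the end, epsilon

- partner is single-handed; left-handed substrate and right-handed substrate are mirror images of each other, charged as a racemate, each of them at the stated concentration
- solid, in amounts per volume of the solution: solid reagent
- what may be going on: left-handed substrate + racemization catalyst <-> right-handed substrate + racemization catalyst; partner + left-handed substrate -> left-handed product; partner + right-handed substrate -> right-handed product; racemization catalyst <-> dormant form; solid reagent <-> partner; racemization catalyst + impurity -> spent catalyst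
- at the start none of the solid reagent is in solution
- an excess is the difference of the two amounts in percent of their sum
- an excess is below zero if the other one leads
- the handed part of partner does not stay in what it makes, so the products of the two hands are mirror images too

Read the two runs row against row. At 3.00 min, west and east hold 31% and 33% left-handed substrate, a gap of 2 percentage points against a scatter of 1.5 points, so take dissolved partner as alike in the two runs at that time; none of the solid reagent is in solution at the start, so do not take partner as steady. At 40.0 min, the right-handed column parts by 7 points: west's products then hold 46.7 mM of partner against 48 mM of solid reagent charged, so take late rates from east.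

Assume racemization is negligible. Let x be the fraction of the right-handed charge left; both hands meet the same partner, however it climbs from zero, so the left-handed fraction is then x^s. East at 15.0 min gives s, the ratio of the logarithms of the two fractions left, as 8.35. East's right-handed reading at 40.0 min gives an average decay constant of 0.0242 /min; read it as a rough mean over those minutes, not as a steady rate.

My reckoning therefore puts x at 48.4% in beta and 69.6% in epsilon. The excess (x − x^s)/(x + x^s) is then 99.0% and 87.0%. Go round once more: beta's answer consumes 48.4 mM of partner, less than its 96.0 mM of solid reagent, so this reckoning keeps solid on hand in beta; that says nothing of how dissolved partner moves with time.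

The forecast names beta, with 94% and 88%, holding that the “resolution is therefore essentially kinetic”; my beta figure lies above its own.

The flask gives beta, with 98.9% in beta and 88.6% in epsilon.

    left-handed substrate + racemization catalyst ⇌ right-handed substrate + racemization catalyst, rate k1*[racemization catalyst]*[left-handed substrate] forward; the back reaction follows from the equilibrium constant (k = 0.268 /M/s)
    partner + left-handed substrate → left-handed product (k = 0.403 /M/s)
    partner + right-handed substrate → right-handed product (k = 0.0458 /M/s)
    racemization catalyst ⇌ dormant form (K = 1.30, k = 0.00274 /s)
    solid reagent ⇌ partner, rate k5*(cs5 - [partner]) while solid is left; crystals form when [partner] > cs5 (solubility = 12.0 mM, k = 0.0196 /s)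
    racemization catalyst + impurity → spent catalyst (k = 14.2 /M/s)

In epsilon at 4.12 min, partner consumes left-handed substrate 74 times faster than the forward racemization step, and the racemization relaxation half-life of 4.81 h is long against 30 min. At its end, 15.0 min, epsilon's 68% of right-handed charge left gives x^s = 3.88%; at that same time the flask holds 4.1% of its left-handed charge.

In the neighbouring flask, epsilon with 24 mM of solid reagent, x = 88% gives x^s = 34.3% and an excess of 43.8%. The computed flask holds 37% and 40.4%.

(The readings are calculated on assumed constants, noise included.)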